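**Assumptions:** Naringin is the commercial (2S) natural product. The (S) descriptor of the target SMILES is the same as that of natural (S)-naringenin.

## Retrosynthetic overview
1. Target **4** comes from (S)-naringenin **2** by installing prenyl groups at C6 and C8 by photoinduced ortho-C–H prenylation of the 7-phenolate. This is the key bond-forming step.
2. **2** comes from naringin **1** by glycoside hydrolysis.
3. The only stereocenter (C2, S) is inherited unchanged from **1**. No ring is formed in the route, because the A, B and C rings are already present, and the two prenyl groups are added last.

## Route

**Step 1**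
Reactants: **1**, naringin (naringenin 7-O-[α-L-rhamnopyranosyl-(1→2)-β-D-glucopyranoside], (2S))
Product: **2**, (S)-naringenin, (2S)-5,7-dihydroxy-2-(4-hydroxyphenyl)chroman-4-one
Conditions: 2 M aq. H2SO4, EtOH (1:1), 80 °C, 4 h; cool, collect precipitate, recrystallize
Reagents that add atoms: none (the water oxygen ends up in the neohesperidose by-product)
Why: Acid-catalysed hydrolysis of the aryl glycoside (oxocarbenium pathway) releases the 7-OH. C2 is untouched because flavanone ring-opening racemization needs base, not acid, so the (S) center is retained from **1**.

**Step 2**
Reactants: **2**, (S)-naringenin; **3**, prenyl bromide (1-bromo-3-methylbut-2-ene)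
Product: **4**, 6,8-diprenylnaringenin, (2S)-5,7-dihydroxy-2-(4-hydroxyphenyl)-6,8-bis(3-methylbut-2-enyl)chroman-4-one
Conditions: **3** (2.4 equiv), Li2CO3 (2.6 equiv), MeCN (0.05 M), N2, 390 nm LEDs, 10–15 °C, 16 h; quench with sat. NH4Cl, extract with EtOAc, silica chromatography
Reagents that add atoms: prenyl bromide, CC(C)=CCBr (supplies both C5H9 units)
Why: Proposed new method: photoinduced C-prenylation of the unprotected flavanone 7-phenolate.
- Mechanism: Li2CO3 deprotonates only the acidic 7-OH. The 4'-OH stays protonated, and the 5-OH is H-bonded to C4=O. The red-tailing 7-phenolate, probably as an ion-pair or EDA complex with **3**, is excited at 390 nm. Dissociative single-electron transfer to **3** gives a phenoxyl radical with spin density at C6/C8, a prenyl radical and LiBr in a solvent cage.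
- Regiochemistry: Coupling occurs at the unhindered primary terminus of the prenyl radical, giving linear prenyl rather than 1,1-dimethylallyl. The resulting cyclohexadienone tautomerizes irreversibly to the phenol.
- Second prenylation: The monoprenyl phenolate is more electron-rich and more red-shifted, so it alkylates faster at the remaining ortho position, giving the 6,8-diprenyl product. No free ortho C–H remains after that.
- Stereocenter: C2 is not involved. The mild carbonate base, low temperature and the 7-phenolate's deactivation of C4=O toward enolization suppress ring-opening racemization.
- Closest known chemistry: photoexcited phenolate/naphtholate alkylation with alkyl halides, and base-mediated C-prenylation of phloroglucinols.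

## Compound list
1 | naringin | OC[C@H]1O[C@@H](Oc3cc(O)c4C(=O)C[C@@H](c5ccc(O)cc5)Oc4c3)[C@H](O[C@@H]2O[C@@H](C)[C@H](O)[C@@H](O)[C@H]2O)[C@@H](O)[C@@H]1O | starting material
2 | (S)-naringenin | O=C1C[C@@H](c2ccc(O)cc2)Oc2cc(O)cc(O)c12 | intermediate
3 | prenyl bromide | CC(C)=CCBr | starting material (reagent)
4 | 6,8-diprenylnaringenin | CC(C)=CCc1c(O)c(CC=C(C)C)c2c(c1O)C(=O)C[C@@H](c1ccc(O)cc1)O2 | target

## Summary
Total steps: 2. Longest linear sequence: 2.

The route has only two steps, so the third failure point below is a second failure mode of Step 2.

**Three most likely failure points**
1. **Step 2, chemo- and regioselectivity (the proposed new step).** Dark SN2 O-prenylation of the phenolate, mixtures of mono-, di- and gem-dialkylated products, or reverse-prenyl coupling could all lower the yield.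
   - Fallback (known chemistry, different mechanism): polar C-alkylation of **2** with **3** in aqueous alkaline medium (Ca(OH)2 or KOH, MeOH/H2O, 0 °C), followed by chromatographic isolation of the 6,8-diprenyl product.
2. **Step 1, hydrolysis.** Incomplete cleavage of the neohesperidoside, or partial loss of ee at high temperature.
   - Fallback: enzymatic deglycosylation of **1** with naringinase at pH 4 and 40 °C, or direct purchase of (S)-naringenin **2**.
3. **Step 2, configurational integrity at C2.** Carbonate-mediated retro-oxa-Michael ring-opening could erode the ee during the 16 h irradiation.
   - Fallback: move to an acidic regime, where flavanones are configurationally stable. Use Lewis-acid (BF3·OEt2) Friedel–Crafts prenylation of **2** with 3-methylbut-2-en-1-ol or 2-methylbut-3-en-2-ol on alumina or in dioxane, accepting a lower yield and chroman by-products.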